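All runs were generated by integration on assumed constants, noise included.

A ratio of two logarithms told me what theta would do, and I reckoned it from these runs.

the same everywhere: free catalyst 10 µM
- theta: starting material 5.0 × 10⁻⁴ M; temperature 70 °C; the very flask that is asked about, followed so far
- beta: starting material 7.5 × 10⁻⁴ M; temperature 65 °C; run made earlier
- flask: starting material 5.0 × 10⁻⁴ M; temperature 70 °C; time 12 min

theta run (percent of the starting material charged)

| time / min | target / % | starting material / % |
|---|---|---|
| 1.00 | 20.6 | 78.4 |
| 2.00 | 24.8 | 73.5 |
| 3.00 | 27.0 | 70.7 |
| 4.00 | 28.3 | 69.7 |
| 5.00 | 29.2 | 68.0 |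
| 6.00 | 30.6 | 67.1 |
| 8.00 | 31.8 | 65.3 |

beta run (percent of the starting material charged)

| time / s | target / % | starting material / % |
|---|---|---|
| 10.0 | 7.9 | 91.5 |
| 15.0 | 10.3 | 90.0 |
| 25.0 | 13.3 | 86.4 |
| 40.0 | 15.9 | 83.9 |
| 50.0 | 16.8 | 82.3 |
| 60.0 | 18.1 | 81.1 |

(standard deviation of a reading: 0.3 percentage points)

- Saturday's: at 12 min raise the temperature by 20 K, then wait 4.0 min
- Thursday's: change nothing and wait 4.0 min more
- Friday's: at 12 min add free catalyst, 100% of the amount charged, then wait 4.0 min
- Monday's: at 12 min take out 90% of the target then present, then wait 4.0 min

- target, in percent of the starting material first charged, at 12 min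
- the remedy with the largest gain of target, or "none" below 2 percentage points (Saturday's / Thursday's / Friday's / Monday's / none)
- target present, with what was taken out counted in, in percent of the starting material first charged, after Saturday's
- target present, with what was taken out counted in, in percent of the starting material first charged, after Thursday's

- target that was removed still counts
- additions bring no volume worth counting

In the theta run I divided the fall of ln c(starting material) by the rise of ln time, between 2.00 min and 8.00 min, and I called this ratio the burn number; it came to 0.0853 as a reading. A steady value would mean that the rate per unit of starting material falls inversely with time. I took that as free catalyst destroying itself in pairs, and read the burn number as conversion set against catalyst death. I then tested whether one number was enough. The beta run, between 25.0 s and 60.0 s, gave a lower slope of 0.0723, close enough for me to keep the form, but the number sets no level. It needs one anchoring reading, and the target needs a selectivity, which I read at 8.00 min as 0.916 of the starting material consumed.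

From that anchor I reckoned 63.1% starting material and 33.8% target at 12 min. For Thursday's I reckoned 35.2% target. Taking the catalyst still present as small beside an addition, I let Friday's repeat the opening fall to 69.7% over 4.00 min, and so reckoned 51.3% target.

The forecast gave 33.8% (from 33.2% to 34.5%), 38% after Saturday's, 35.3% after Thursday's, and chose Friday's: “Fresh catalyst restarts the fast burst”.

The flask gave 34.1% target, 37.0% after Saturday's and 35.4% after Thursday's, and Friday's was best, with a gain of 14 percentage points.

free catalyst + target → free catalyst + over-reaction product (k = 706 M⁻¹ s⁻¹, Ea = 50.0 kJ mol⁻¹); 2 free catalyst → spent catalyst (k = 10500 M⁻¹ s⁻¹, Ea = 26.0 kJ mol⁻¹); starting material + free catalyst → free catalyst + target (k = 1950 M⁻¹ s⁻¹, Ea = 47.0 kJ mol⁻¹); (constants at 70 °C) Reckoning with the product of charged free catalyst and time, I set a neighbouring flask charged with 4.0 × 10⁻⁶ M of free catalyst, at 12 min, beside the asked flask at 4.80 min. The burn number put that at 68.2% starting material and 29.1% target. The neighbouring flask held 68.2% starting material and 29.5% target.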